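The numbers in the tables are calculated with made-up constants; noise was put on by code.

The larch run was my ruler for the ash flask, whose state at 12 h I wanted from the earlier readings.

| flask | starting material | free catalyst | remark | time |
|---|---|---|---|---|
| ash | 20 mM (fed, over 8.0 h) | 3.4 mM | the very flask that is asked about, followed so far; the fed solution adds 0.25 times the starting volume |  |
| larch | 20 mM (fed, over 8.0 h) | 1.7 mM | run made earlier; the fed solution adds 0.25 times the starting volume |  |
| flask | 20 mM (fed, over 8.0 h) | 3.4 mM | the fed solution adds 0.25 times the starting volume | 12 h |

- ash (time / h: starting material / %, catalyst intermediate B / %): 0.667: 10, 2; 1.33: 14, 1; 2.00: 20, 1; 2.50: 22, 0; 3.00: 23, 2; 4.00: 33, 1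
- larch (time / h: starting material / %, catalyst intermediate B / %): 1.00: 11, 1; 1.50: 15, 2; 2.50: 26, 0; 4.00: 41, 3; 8.00: 65, 2; 12.0: 41, 5

(scatter of a reading: 1.5 percentage points)

- amount of starting material in the flask at 12 h, in percent of the starting material charged
- amount of catalyst intermediate B in the flask at 12 h, in percent of the starting material charged
- amount of target in the flask at 12 h, in percent of the starting material charged

- charges are per starting volume, the dose included; the dosed solution carries all of it
- percentages count the whole charge, also what has not yet gone in

After the larch feed ended, [starting material] fell from 65% at 8.00 h to 41% at 12.0 h. Taking logarithms turned that fall into a slope of 0.115 h⁻¹. This reading is a pseudo-first-order loss constant, the fractional loss of starting material per hour after the feed has stopped. I assumed that it scales with the free catalyst charged, and ash has twice the larch charge, which gave 0.230 h⁻¹. As a test, I ran the steady feed against this constant up to 4.00 h in ash and got 32.7%, while the reading there was 33%.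

Then I built up the flask. Treating the main step as a first-order loss, with the whole charge present from the start, I reckoned 6.33% of the starting material at 12 h. Adding the feed gave 45.7% at 8.0 h and 18.2% at 12 h. The constant was read at full volume, so I next scaled it in inverse proportion to the volume while the volume was still growing, and that gave 17.5%. Last came catalyst intermediate B. I borrowed the last larch reading of 5% for it, a single scattered reading from the run with less free catalyst charged, and, counting no other species, that left 77.5% as target.

The forecast, higher than my figure for starting material, said 21% (17% to 26%), with 1.5% of catalyst intermediate B (0.5% to 3.5%) and 77.5% of target (71% to 82%). Its ground was “Doubling the catalyst roughly doubles the rate constant”.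

At 12 h the ash flask gave 20.3% of starting material, 5.39% of catalyst intermediate B and 73.9% of target, so the forecast held within its tolerance.

    catalyst intermediate B ⇌ free catalyst + target (K = 0.0290 M, k = 4.80 h⁻¹)
    catalyst intermediate A ⇌ catalyst intermediate B (K = 20.0, k = 28.0 h⁻¹)
    starting material + free catalyst → catalyst intermediate A (k = 110 M⁻¹ h⁻¹)

For the neighbour charged with 0.85 mM of free catalyst and read at 12 h, the larch constant scales to 0.0576 h⁻¹. The same reckoning with the growing volume gives 62.7% of starting material. That neighbour held 64.6% of starting material and 34.1% of target.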